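**Strategy.** Everything rests on disconnecting ring C of the epigallocatechin unit across C4–C4a and O1–C2. The phloroglucinol ring A is a 1,3-C,O-dinucleophile (C4a and the O1 phenol), and C2–C3–C4 is a three-carbon dielectrophile whose cis C2-aryl/C3-hydroxyl pattern is stored in a cis-epoxide. In one titanium-templated operation the whole upper half, phenol 13 (2,4-trans flavan already on the future C8), is united with cis-epoxy aldehyde 6: ortho-hydroxyalkylation forms C4–C4a, then 6-endo epoxide opening forms O1–C2 with inversion, fixing C2 and C3. Ionic removal of the C4 hydroxyl and hydrogenolysis of seven benzyl ethers complete the route.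

Key step: step 9

Remark: compounds 1, 2, 7, 9 and 12 are taken as commercial; flavan numbering is used ("upper unit" = the 7,4'-dioxygenated flavan, "lower unit" = the epigallocatechin unit), and the carbinol centre C4 of the lower unit made in step 9 is left undefined in 14 and 15 because both epimers give the same CH2 in step 10.

Step 1
Reactants: 1 3,4,5-tris(benzyloxy)benzaldehyde; 2 ethyl 2-(diphenoxyphosphoryl)acetate
Product: 3 ethyl (2Z)-3-[3,4,5-tris(benzyloxy)phenyl]prop-2-enoate
Conditions: NaH, THF, −78 °C → 0 °C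
Reagents that add atoms: none
Why: Z-selective Horner–Wadsworth–Emmons olefination, in which the electron-poor diaryl phosphonate lets the kinetically formed cis-oxaphosphetane collapse before it equilibrates, so the Z-enoate should predominate and the minor E-isomer is removed by chromatography.

Step 2
Reactants: 3 ethyl (2Z)-3-[3,4,5-tris(benzyloxy)phenyl]prop-2-enoate
Product: 4 (2Z)-3-[3,4,5-tris(benzyloxy)phenyl]prop-2-en-1-ol
Conditions: i-Bu2AlH (2.2 equiv), CH2Cl2, −78 °C
Reagents that add atoms: none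
Why: 1,2-reduction of the conjugated ester by the aluminium hydride at low temperature should give the allylic alcohol without touching the benzyl ethers or the Z double bond.

Step 3
Reactants: 4 (2Z)-3-[3,4,5-tris(benzyloxy)phenyl]prop-2-en-1-ol
Product: 5 {(2R,3S)-3-[3,4,5-tris(benzyloxy)phenyl]oxiran-2-yl}methanol (cis-epoxide)
Conditions: Ti(OiPr)4 (20 mol%), D-(−)-diisopropyl tartrate (24 mol%), t-BuOOH, 4 Å molecular sieves, CH2Cl2, −20 °C
Reagents that add atoms: tert-butyl hydroperoxide, CC(C)(C)OO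
Why: Sharpless asymmetric epoxidation, in which the D-(−)-tartrate complex directs oxygen transfer to the face that makes the carbinol-bearing epoxide carbon R while the Z geometry is carried into the cis-epoxide, so both stereocentres (2R,3S) are set here by reagent control.

Step 4
Reactants: 5 {(2R,3S)-3-[3,4,5-tris(benzyloxy)phenyl]oxiran-2-yl}methanol
Product: 6 (2S,3S)-3-[3,4,5-tris(benzyloxy)phenyl]oxirane-2-carbaldehyde (cis-epoxide)
Conditions: Dess–Martin periodinane, NaHCO3, CH2Cl2, 0 °C
Reagents that add atoms: none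
Why: Dess–Martin oxidation under bicarbonate buffer is mild enough for the acid-sensitive aryl epoxide, and the epoxide carbon next to the aldehyde resists enolisation, so the cis configuration should hold if crude 6 is used at once (the descriptor changes only because of priorities).

Step 5
Reactants: 7 7-hydroxy-4H-chromen-4-one
Product: 8 7-(benzyloxy)-4H-chromen-4-one
Conditions: BnBr, K2CO3, DMF, rt
Reagents that add atoms: benzyl bromide, BrCc1ccccc1
Why: Williamson ether synthesis on the acidic phenol installs a benzyl group that is removed with all the others at the end.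

Step 6
Reactants: 8 7-(benzyloxy)-4H-chromen-4-one; 9 [4-(benzyloxy)phenyl]boronic acid
Product: 10 (2S)-7-(benzyloxy)-2-[4-(benzyloxy)phenyl]-2,3-dihydro-4H-chromen-4-one
Conditions: Pd(OCOCF3)2 (5 mol%), (R)-t-BuPyOx (6 mol%), NH4PF6 (30 mol%), H2O, ClCH2CH2Cl, 60 °C
Reagents that add atoms: none
Why: palladium-catalysed asymmetric conjugate addition of an arylboronic acid to a chromone (transmetallation to divalent palladium, insertion of C2=C3, protonolysis of the palladium enolate), in which the pyridine–oxazoline ligand controls the face of insertion; the ligand enantiomer is chosen so that C2 is S, and the (R)-ligand is expected to be that one by analogy with carbocyclic enones.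

Step 7
Reactants: 10 (2S)-7-(benzyloxy)-2-[4-(benzyloxy)phenyl]-2,3-dihydro-4H-chromen-4-one
Product: 11 (2S,4S)-7-(benzyloxy)-2-[4-(benzyloxy)phenyl]-3,4-dihydro-2H-chromen-4-ol (2,4-cis)
Conditions: NaBH4, MeOH/THF, 0 °C
Reagents that add atoms: none
Why: borohydride reduction of the flavanone with hydride delivered trans to the equatorial 2-aryl group should give the 2,4-cis alcohol (4S), whose configuration is in any case erased on ionisation in step 8.

Step 8
Reactants: 11 (2S,4S)-7-(benzyloxy)-2-[4-(benzyloxy)phenyl]-3,4-dihydro-2H-chromen-4-ol; 12 3,5-bis(benzyloxy)phenol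
Product: 13 3,5-bis(benzyloxy)-2-{(2S,4R)-7-(benzyloxy)-2-[4-(benzyloxy)phenyl]-3,4-dihydro-2H-chromen-4-yl}phenol (2,4-trans)
Conditions: BF3·OEt2 (20 mol%), 12 (3 equiv), CH2Cl2, −78 → −30 °C
Reagents that add atoms: none
Why: Friedel–Crafts alkylation through the flavan-4-yl cation (stabilised by O1 and the 7-benzyloxy group), in which the phenol should react at the carbon flanked by OH and OBn and not at the more hindered one between two OBn groups, as in the acid-mediated cinnamylation of this phenol, and pseudo-axially on the face anti to the equatorial 2-aryl group, which sets C4 as R; excess 12 suppresses double alkylation.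

Step 9
Reactants: 13 3,5-bis(benzyloxy)-2-{(2S,4R)-7-(benzyloxy)-2-[4-(benzyloxy)phenyl]-3,4-dihydro-2H-chromen-4-yl}phenol; 6 (2S,3S)-3-[3,4,5-tris(benzyloxy)phenyl]oxirane-2-carbaldehyde
Product: 15 (2R,3R)-5,7-bis(benzyloxy)-8-{(2S,4R)-7-(benzyloxy)-2-[4-(benzyloxy)phenyl]-3,4-dihydro-2H-chromen-4-yl}-2-[3,4,5-tris(benzyloxy)phenyl]-3,4-dihydro-2H-chromene-3,4-diol (2,3-cis; C4 epimers), via epoxy salicyl alcohol 14 (not isolated)
Conditions: Ti(OiPr)4 (1.2 equiv), toluene, rt, then evaporation; 6 (1.2 equiv), CH2Cl2, −20 °C → rt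
Reagents that add atoms: none
Why: Proposed new method: exchange of one isopropoxide gives the titanium phenoxide of 13, which binds the aldehyde of 6 and delivers the only free ortho carbon of ring A (the future C4a) to the carbonyl carbon through a six-membered metal-templated transition state, forming C4–C4a and titanium-bound 14. The metal then holds a 2,3-epoxy alkoxide and activates the epoxide, so that the phenolic oxygen attacks the benzylic, alkoxyaryl-stabilised epoxide carbon from the rear and forms O1–C2. The closest known reaction types are the ortho-specific hydroxyalkylation of titanium and magnesium phenoxides with aldehydes, the Ti(OiPr)4-mediated opening of 2,3-epoxy alcohols at the carbon remote from the carbinol, and the 6-endo cyclisation of 2-(3-aryl-2,3-epoxypropyl)phenols to flavan-3-ols; what is new is their union in one operation on an epoxy aldehyde. Ring C is closed in the 6-endo-tet mode by the O1–C2 bond after the intermolecular C4–C4a bond; if the phenoxide were to open the epoxide first, ring closure by hydroxyalkylation would give the same product. C2 becomes R by inversion of the S benzylic epoxide carbon and C3 keeps its C–O bond and thus its configuration, so the cis-epoxide is translated into the 2,3-cis pattern under substrate control, while C4 forms as an epimeric mixture that step 10 removes. The step needs ortho rather than para attack on ring A, secured by the metal tether (the carbon between the two benzyloxy groups cannot be reached), and 6-endo rather than 5-exo opening, secured by the benzylic terminus and the titanium epoxy-alkoxide chelate.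

Step 10
Reactants: 15 (2R,3R)-5,7-bis(benzyloxy)-8-{(2S,4R)-7-(benzyloxy)-2-[4-(benzyloxy)phenyl]-3,4-dihydro-2H-chromen-4-yl}-2-[3,4,5-tris(benzyloxy)phenyl]-3,4-dihydro-2H-chromene-3,4-diol
Product: 16 (2R,3R)-5,7-bis(benzyloxy)-8-{(2S,4R)-7-(benzyloxy)-2-[4-(benzyloxy)phenyl]-3,4-dihydro-2H-chromen-4-yl}-2-[3,4,5-tris(benzyloxy)phenyl]-3,4-dihydro-2H-chromen-3-ol
Conditions: Et3SiH (5 equiv), CF3CO2H (3 equiv), CH2Cl2, −40 → 0 °C
Reagents that add atoms: none
Why: ionic hydrogenation, in which only the C4 hydroxyl (benzylic and ortho/para to the two alkoxy groups of ring A) ionises and the cation is reduced by the silane to CH2, leaving the C3 alcohol, the benzyl ethers, the interflavan bond of the 5-deoxy upper unit and all four stereocentres untouched.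

Step 11
Reactants: 16 (2R,3R)-5,7-bis(benzyloxy)-8-{(2S,4R)-7-(benzyloxy)-2-[4-(benzyloxy)phenyl]-3,4-dihydro-2H-chromen-4-yl}-2-[3,4,5-tris(benzyloxy)phenyl]-3,4-dihydro-2H-chromen-3-ol
Product: 17 (2R,3R)-8-[(2S,4R)-7-hydroxy-2-(4-hydroxyphenyl)-3,4-dihydro-2H-chromen-4-yl]-2-(3,4,5-trihydroxyphenyl)-3,4-dihydro-2H-chromene-3,5,7-triol
Conditions: H2 (1 atm), Pd(OH)2/C, THF/MeOH, rt
Reagents that add atoms: none
Why: hydrogenolysis of all seven benzyl ethers should release the target, since the cyclic benzylic C2–O1 ethers and the diarylmethine C4 of the upper unit are not cleaved under such mild conditions, as is usual in the debenzylation of protected flavan-3-ols and their dimers.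

**Compound list**

1 | 3,4,5-tris(benzyloxy)benzaldehyde | O=Cc1cc(OCc2ccccc2)c(OCc2ccccc2)c(OCc2ccccc2)c1 | starting material
2 | ethyl 2-(diphenoxyphosphoryl)acetate | CCOC(=O)CP(=O)(Oc1ccccc1)Oc1ccccc1 | starting material
3 | ethyl (2Z)-3-[3,4,5-tris(benzyloxy)phenyl]prop-2-enoate | CCOC(=O)/C=C\c1cc(OCc2ccccc2)c(OCc2ccccc2)c(OCc2ccccc2)c1 | intermediate
4 | (2Z)-3-[3,4,5-tris(benzyloxy)phenyl]prop-2-en-1-ol | OC/C=C\c1cc(OCc2ccccc2)c(OCc2ccccc2)c(OCc2ccccc2)c1 | intermediate
5 | {(2R,3S)-3-[3,4,5-tris(benzyloxy)phenyl]oxiran-2-yl}methanol (cis) | OC[C@H]1O[C@H]1c1cc(OCc2ccccc2)c(OCc2ccccc2)c(OCc2ccccc2)c1 | intermediate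
6 | (2S,3S)-3-[3,4,5-tris(benzyloxy)phenyl]oxirane-2-carbaldehyde (cis) | O=C[C@H]1O[C@H]1c1cc(OCc2ccccc2)c(OCc2ccccc2)c(OCc2ccccc2)c1 | intermediate
7 | 7-hydroxy-4H-chromen-4-one | O=c1ccoc2cc(O)ccc12 | starting material
8 | 7-(benzyloxy)-4H-chromen-4-one | O=c1ccoc2cc(OCc3ccccc3)ccc12 | intermediate
9 | [4-(benzyloxy)phenyl]boronic acid | OB(O)c1ccc(OCc2ccccc2)cc1 | starting material
10 | (2S)-7-(benzyloxy)-2-[4-(benzyloxy)phenyl]-2,3-dihydro-4H-chromen-4-one | C(c1ccccc1)Oc1ccc([C@@H]2CC(=O)c3ccc(OCc4ccccc4)cc3O2)cc1 | intermediate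
11 | (2S,4S)-7-(benzyloxy)-2-[4-(benzyloxy)phenyl]-3,4-dihydro-2H-chromen-4-ol (2,4-cis) | C(c1ccccc1)Oc1ccc([C@@H]2C[C@H](O)c3ccc(OCc4ccccc4)cc3O2)cc1 | intermediate
12 | 3,5-bis(benzyloxy)phenol | Oc1cc(OCc2ccccc2)cc(OCc2ccccc2)c1 | starting material
13 | 3,5-bis(benzyloxy)-2-{(2S,4R)-7-(benzyloxy)-2-[4-(benzyloxy)phenyl]-3,4-dihydro-2H-chromen-4-yl}phenol (2,4-trans) | C(c1ccccc1)Oc1ccc([C@@H]2C[C@@H](c3c(OCc4ccccc4)cc(OCc4ccccc4)cc3O)c3ccc(OCc4ccccc4)cc3O2)cc1 | intermediate
14 | 3,5-bis(benzyloxy)-2-{(2S,4R)-7-(benzyloxy)-2-[4-(benzyloxy)phenyl]-3,4-dihydro-2H-chromen-4-yl}-6-(hydroxy{(2R,3S)-3-[3,4,5-tris(benzyloxy)phenyl]oxiran-2-yl}methyl)phenol (carbinol epimers; shown as the free alcohol, titanium-bound in the flask) | C(c1ccccc1)Oc1ccc([C@@H]2C[C@@H](c3c(OCc4ccccc4)cc(OCc4ccccc4)c(C(O)[C@H]4O[C@H]4c4cc(OCc5ccccc5)c(OCc5ccccc5)c(OCc5ccccc5)c4)c3O)c3ccc(OCc4ccccc4)cc3O2)cc1 | intermediate (not isolated)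
15 | (2R,3R)-5,7-bis(benzyloxy)-8-{(2S,4R)-7-(benzyloxy)-2-[4-(benzyloxy)phenyl]-3,4-dihydro-2H-chromen-4-yl}-2-[3,4,5-tris(benzyloxy)phenyl]-3,4-dihydro-2H-chromene-3,4-diol (2,3-cis; C4 epimers) | C(c1ccccc1)Oc1ccc([C@@H]2C[C@@H](c3c(OCc4ccccc4)cc(OCc4ccccc4)c4c3O[C@H](c3cc(OCc5ccccc5)c(OCc5ccccc5)c(OCc5ccccc5)c3)[C@H](O)C4O)c3ccc(OCc4ccccc4)cc3O2)cc1 | intermediate
16 | (2R,3R)-5,7-bis(benzyloxy)-8-{(2S,4R)-7-(benzyloxy)-2-[4-(benzyloxy)phenyl]-3,4-dihydro-2H-chromen-4-yl}-2-[3,4,5-tris(benzyloxy)phenyl]-3,4-dihydro-2H-chromen-3-ol | C(c1ccccc1)Oc1ccc([C@@H]2C[C@@H](c3c(OCc4ccccc4)cc(OCc4ccccc4)c4c3O[C@H](c3cc(OCc5ccccc5)c(OCc5ccccc5)c(OCc5ccccc5)c3)[C@H](O)C4)c3ccc(OCc4ccccc4)cc3O2)cc1 | intermediate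
17 | (2R,3R)-8-[(2S,4R)-7-hydroxy-2-(4-hydroxyphenyl)-3,4-dihydro-2H-chromen-4-yl]-2-(3,4,5-trihydroxyphenyl)-3,4-dihydro-2H-chromene-3,5,7-triol | Oc1ccc([C@@H]2C[C@@H](c3c(O)cc(O)c4c3O[C@H](c3cc(O)c(O)c(O)c3)[C@H](O)C4)c3ccc(O)cc3O2)cc1 | target

**Step count.** Total: 11 steps. Longest linear sequence: 7 steps (1–4 then 9–11, or 5–11).

**Steps most likely to fail**

1. Step 9 (Proposed new method). The titanium phenoxide may add too slowly to the epoxy aldehyde, isopropoxide may compete as nucleophile or reductant, the ring may close 5-exo, or the electron-rich benzylic epoxide may ionise and lose its stereochemical integrity. The fallback uses known chemistry, forms the two bonds in the opposite order in separate steps, sets out from 13 and 5 and comes back at 16. The phenoxide of 13 (NaOH aq, dioxane, 70 °C) should open the cis-epoxy alcohol 5 at its benzylic carbon with inversion, as is established for 3-arylglycidols, to give the aryl ether diol F1. Selective sulfonylation of the primary hydroxyl (TsCl, Et3N, Bu2SnO cat., CH2Cl2) gives the monotosylate F2, and K2CO3 in MeOH closes the terminal epoxide F3. A Lewis acid-promoted intramolecular Friedel–Crafts epoxide–arene cyclisation (BF3·OEt2, CH2Cl2, −78 °C), 6-endo at the terminal epoxide carbon and possible only at the one free ortho position, should then give 16 directly, so step 10 is not needed.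

2. Step 8. The flavan-4-yl cation may be captured at the ring carbon between the two benzyloxy groups, or on the face syn to the 2-aryl group, or twice. The fallback replaces intermolecular capture by delivery from oxygen, sets out from 11 and 12 and comes back at 13. Mitsunobu etherification (PPh3, DIAD, THF, 0 °C) should invert C4 and give the 2,4-trans aryl ether F4. A Lewis acid-induced 1,3-shift from oxygen to carbon (BF3·OEt2 cat., CH2Cl2, −78 °C) should then return the cation within the ion pair to the ortho carbon on the face the oxygen left, giving 13.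

3. Step 3. Epoxidation of the Z-disubstituted allylic alcohol may be slow and only moderately enantioselective, and the titanium Lewis acid may open the electron-rich cis-epoxide. The fallback changes the epoxidation to one that needs no allylic alcohol, sets out from 3 and comes back at 6. Jacobsen–Katsuki epoxidation of the Z-enoate 3 with the (S,S)-enantiomer of chloro[N,N'-bis(3,5-di-tert-butylsalicylidene)-1,2-cyclohexanediaminato]manganese (trivalent manganese), NaOCl and 4-phenylpyridine N-oxide in CH2Cl2 at 0 °C should give the cis-glycidic ester F5. Partial reduction (i-Bu2AlH, 1 equiv, toluene, −78 °C) then gives 6, bypassing 4 and 5.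

**Further compounds**

F1 | step 9 | (2R,3R)-3-(3,5-bis(benzyloxy)-2-{(2S,4R)-7-(benzyloxy)-2-[4-(benzyloxy)phenyl]-3,4-dihydro-2H-chromen-4-yl}phenoxy)-3-[3,4,5-tris(benzyloxy)phenyl]propane-1,2-diol | C(c1ccccc1)Oc1ccc([C@@H]2C[C@@H](c3c(OCc4ccccc4)cc(OCc4ccccc4)cc3O[C@H](c3cc(OCc5ccccc5)c(OCc5ccccc5)c(OCc5ccccc5)c3)[C@H](O)CO)c3ccc(OCc4ccccc4)cc3O2)cc1
F2 | step 9 | (2R,3R)-3-(3,5-bis(benzyloxy)-2-{(2S,4R)-7-(benzyloxy)-2-[4-(benzyloxy)phenyl]-3,4-dihydro-2H-chromen-4-yl}phenoxy)-2-hydroxy-3-[3,4,5-tris(benzyloxy)phenyl]propyl 4-methylbenzenesulfonate | C(c1ccccc1)Oc1ccc([C@@H]2C[C@@H](c3c(OCc4ccccc4)cc(OCc4ccccc4)cc3O[C@H](c3cc(OCc5ccccc5)c(OCc5ccccc5)c(OCc5ccccc5)c3)[C@H](O)COS(=O)(=O)c3ccc(C)cc3)c3ccc(OCc4ccccc4)cc3O2)cc1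
F3 | step 9 | (2R)-2-[(R)-(3,5-bis(benzyloxy)-2-{(2S,4R)-7-(benzyloxy)-2-[4-(benzyloxy)phenyl]-3,4-dihydro-2H-chromen-4-yl}phenoxy)[3,4,5-tris(benzyloxy)phenyl]methyl]oxirane | C(c1ccccc1)Oc1ccc([C@@H]2C[C@@H](c3c(OCc4ccccc4)cc(OCc4ccccc4)cc3O[C@H](c3cc(OCc5ccccc5)c(OCc5ccccc5)c(OCc5ccccc5)c3)[C@H]3CO3)c3ccc(OCc4ccccc4)cc3O2)cc1
F4 | step 8 | (2S,4R)-7-(benzyloxy)-2-[4-(benzyloxy)phenyl]-4-[3,5-bis(benzyloxy)phenoxy]-3,4-dihydro-2H-chromene (2,4-trans) | C(c1ccccc1)Oc1ccc([C@@H]2C[C@@H](Oc3cc(OCc4ccccc4)cc(OCc4ccccc4)c3)c3ccc(OCc4ccccc4)cc3O2)cc1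
F5 | step 3 | ethyl (2S,3S)-3-[3,4,5-tris(benzyloxy)phenyl]oxirane-2-carboxylate (cis) | CCOC(=O)[C@H]1O[C@H]1c1cc(OCc2ccccc2)c(OCc2ccccc2)c(OCc2ccccc2)c1
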